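## The problem

The target is a (3R)-isoflavan: ring A is fused to the dihydropyran ring C, and ring B sits on C3, the only stereocentre. C3 is benzylic but has no carbonyl next to it in the target, so it cannot be corrected late and has nothing else to control. It must be set absolutely while an acyl group is still attached, and the only other centre on the way, a transient oxirane carbon, needs no control. Four phenolic oxygens have different fates. O1 is the ring ether, while 7-OH, 2'-OH and 4'-OH end up free, so they must be told apart during the synthesis. Ring B carries a 1,1-dimethylallyl group on C5', a hindered aryl–quaternary carbon bond next to 4'-OH. Ring A carries on C8, between O7 and O1, a 3-hydroxy-3-methylbutyl chain, which is a hydrated prenyl group. The monosubstituted alkene rules out hydrogenation once it is present. Acid would close the tertiary alcohol onto O7 (2,2-dimethylchroman) and cyclise the ortho-allyl phenols, and the free resorcinol-type rings oxidise easily. The feature that opens the route is that each five-carbon unit lies ortho to a phenol oxygen (C5' beside O4', C8 beside O7) while the para carbons C1' and C4a are substituted. Each unit is therefore the [3,3] product of an aryl allyl ether of the opposite allyl sense. The structure does not decide which ortho carbon is used: C3' or C5' on ring B, C6 or C8 on ring A. In a 7-alkoxychroman O1 is a meta donor and gives no bias toward C8, so that choice has to be enforced by substituents placed for the purpose.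

## Retrosynthesis

**Tertiary alcohol (28 back to 24).** The C–O bond of the carbinol and one C–H bond are removed, which leads from 28 through the silyl ethers 27, 26 and 25 to the 8-prenyl phenol 24. Acid hydration or oxymercuration would cyclise onto O7 or attack the terminal alkene. Epoxidation of the electron-rich trisubstituted alkene (26) and hydride opening at the secondary carbon (27) avoid acid and use the large difference in electron density between the two alkenes. The price is that the phenols must be capped (25), since a free 7-OH would open the epoxide. The final fluoride step has to free three silyl ethers without acid.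

**Blocking bromine (24 back to 23).** The C6–H bond is traced back to C6–Br. The bromine has no place in the target; it is carried so that the ring-A shift in the key step has only C8 to go to. Its removal asks for a reduction that leaves a vinyl group, a prenyl group and two phenols alone.

**Both five-carbon units at once (23 back to 21).** The bonds C5'–C(quaternary) and C8–C1'' are cut, and each allyl unit is returned to the neighbouring oxygen with inverted sense. This gives the bis-ether 21, with a prenyl ether on O4', a 1,1-dimethylallyl ether on O7, a triisopropylsilyl group on O2' and bromine on C6. The mono-rearranged phenol 22 lies between them. Friedel–Crafts prenylation cannot give the branched group and is unselective. Coupling a tertiary allyl metal to an aryl halide normally delivers the linear isomer. The rearrangement makes the hindered aryl–quaternary bond intramolecularly and lets the whole core be assembled without any C-allyl group. The forward step must give ortho selectivity on both rings and must tolerate two ethers of very different reactivity in one flask.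

**Three ether bonds (21 back to 14).** O2'–Si, O4'–CH2 and O7–C(tertiary) are cut in turn: 21 from phenol 20, 20 from diol 18 and prenyl bromide 19, 18 from bis-silyl ether 17, and 17 from phenol 14 and the carbonate 16, itself made from 2-methylbut-3-en-2-ol 15. The tertiary ether is made first, while ring B is still fully silylated, so that 7-OH is the only nucleophile. The forward sequence needs one site-selective step, alkylation of O4' in preference to the hindered O2' of 18.

**Ring C (14 back to 12).** The O1–C2 bond is cut to the phenol-alcohol 13, which comes from the bis-MOM ether 12 by acid. Closing the ring by etherification of a primary alcohol keeps C3 untouched. Removing both MOM groups together frees 7-OH at the moment it is needed for the next ether. The 2'-oxygen must stay protected so that ring B cannot close a five-membered ring on the same carbon.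

**The stereocentre (12 back to 10 and 4).** The C3–C4 bond is cut to the enolate of the N-arylacetyl oxazolidinone 10 and the benzylic bromide 4, with 11 as the alkylation product and 12 as its reduction product. An auxiliary alkylation is preferred here to a catalytic reduction of an isoflavene because it delivers C2 directly at the alcohol level and is dependable for arylacetyl imides. After reduction no carbonyl remains next to C3.

**The two aromatic halves.** Imide 10 comes from acid 7 and (R)-4-benzyloxazolidin-2-one 8 through the mixed anhydride 9, and 7 from 2,4-dihydroxyphenylacetic acid 5 through the silyl ester 6. Bromide 4 comes from alcohol 3, aldehyde 2 and 5-bromo-2,4-dihydroxybenzaldehyde 1. Acid-labile MOM groups on ring A and fluoride-labile silyl groups on ring B give the two levels of orthogonality the later steps need. Hydrogenolysis is never required, so the bromine survives.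

## Roads not taken

**Alternative 1:** ring A is built by a tethered benzannulation. The cut is C7–C8 and C4a–C8a; the substrate A2 joins a 2-substituted cyclobutenone to an alkynyl ether through the C4–C3–C2–O1 chain. Heating A2 should open the four-membered ring, add the resulting ketene unit across the alkyne, open again and close by a six-electron electrocyclisation, giving ring A and ring C of A1 together.
- Merits: the substitution pattern of ring A is fixed by construction, so there is no C6 isomer and no blocking group. The side chain arrives as the protected tertiary alcohol, so the end game is one fluoride step.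
- Weak points: A2 needs C3 set beforehand and a ring B that already carries the quaternary group, so the hard aryl–quaternary bond still has to be made elsewhere. An alkynyl ether whose oxygen bears a CH2–CH(aryl) unit has a β-hydrogen and can fragment by a retro-ene path at the temperatures the annulation needs, cutting C2–O1. The cyclobutenone is sensitive, and an oxygen-tethered variant that closes a six-membered heterocycle has little precedent.
- Comparison: this road is better in regiocontrol on ring A and saves the epoxidation and hydride steps. The chosen plan sets against it a bromine that costs one removal step, reaction types that are all established on their substrate classes, and two purchasable aromatic starting materials.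

**Alternative 2:** a three-component coupling across a vinyl linchpin. The cut is C3–C1' and C4–C4a. Vinyllithium A5 adds to the boron of the ring-B boronic ester A4. With the ring-A aryl triflate A6 and a palladium catalyst bearing a chiral bisphosphine, ring B should shift from boron to the adjacent carbon while the ring-A aryl is delivered to the terminal carbon, giving the secondary boronate A3.
- Merits: it is the most convergent of the four plans and sets C3 by catalysis, without attaching and removing an auxiliary.
- Weak points: A3 still lacks C2 and ring C, so homologation of the boronate, oxidation, MOM removal and ring closure follow. The acid needed for the MOM group meets a tertiary silyl ether and an ortho-(1,1-dimethylallyl) silyl ether. The migrating aryl of A4 has an ortho silyloxy group, and A6 is an electron-rich ortho-substituted triflate, so both the shift and the oxidative addition are at the hindered end of what this coupling handles. The terminal alkene of A4 can insert into the arylpalladium species. Both five-carbon units must be placed on the separate rings first.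
- Comparison: better in convergence and in catalytic control of C3. The chosen plan sets against it an alkylation that gives C2 at the right oxidation level two steps from ring C, and one late operation for both five-carbon units.

**Alternative 3:** a quinone methide is intercepted by a catalyst-bound enolate. The cut is C3–C4 and C2–O1 at the lactone level. Base should release the quinone methide A9 from the sulfone A8. C3 of the enolate that a chiral isothiourea forms from the activated acid A10 adds to its methylene carbon, and the phenoxide then acylates and frees the catalyst, giving the lactone A7.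
- Merits: one catalytic step sets C3 and closes ring C, so the route to the bicyclic core is shorter than the auxiliary sequence.
- Weak points: in A7 the C3–H is benzylic and α to an aryl ester, so it is prone to epimerisation. C2 has to be brought down from the lactone to CH2 by reduction and re-closure. A9 has an unsubstituted methylene terminus, the most reactive and least discriminating kind of such acceptor. Both rings must again be fully decorated in advance.
- Comparison: better in step count to the chroman skeleton and in using a catalyst for asymmetry. The chosen plan sets against it configurational security: after step 7 no carbonyl is next to C3, so the centre should survive thirteen further steps, including heating to 190 °C.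

Key step: step 15

Assumption: compounds 1, 5, 8, 15 and 19 are taken as purchasable; metal salts of numbered compounds formed in passing (the enolate of 10, the alkoxide of 15, phenoxides) are not counted as separate compounds; the oxirane carbon of 26 is formed as both epimers and left so, since it becomes CH2 in step 19.

Step 1
Reactants: 1 5-bromo-2,4-dihydroxybenzaldehyde
Product: 2 5-bromo-2,4-bis(methoxymethoxy)benzaldehyde
Conditions: MOMCl, i-Pr2NEt, CH2Cl2, 0 °C to 40 °C
Reagents that add atoms: chloromethyl methyl ether COCCl
Why: O-Alkylation of both phenols with a chloromethyl ether (MOM protection); excess reagent and warming overcome the hydrogen-bonded 2-OH, and the acetals tolerate the base and hydride steps up to step 8.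

Step 2
Reactants: 2 5-bromo-2,4-bis(methoxymethoxy)benzaldehyde
Product: 3 [5-bromo-2,4-bis(methoxymethoxy)phenyl]methanol
Conditions: NaBH4, MeOH, 0 °C
Reagents that add atoms: none
Why: Borohydride reduction of an aryl aldehyde; the aryl bromide and the MOM ethers are inert.

Step 3
Reactants: 3 [5-bromo-2,4-bis(methoxymethoxy)phenyl]methanol
Product: 4 1-bromo-5-(bromomethyl)-2,4-bis(methoxymethoxy)benzene
Conditions: CBr4, PPh3, CH2Cl2, 0 °C
Reagents that add atoms: carbon tetrabromide BrC(Br)(Br)Br
Why: Appel bromination is neutral, so the acid-labile MOM acetals survive; the electron-rich benzylic bromide ionises easily and is used at once in step 6.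

Step 4
Reactants: 5 2,4-dihydroxyphenylacetic acid
Product: 7 2,4-bis(triisopropylsilyloxy)phenylacetic acid, via tris-silylated ester 6 (not isolated)
Conditions: TIPSCl, imidazole, DMF, rt; then AcOH, THF, H2O, rt
Reagents that add atoms: triisopropylsilyl chloride CC(C)[Si](Cl)(C(C)C)C(C)C
Why: Exhaustive silylation followed by selective hydrolysis of the silyl ester, whose acyloxy leaving group makes it far more labile than the two aryl silyl ethers, which withstand mild aqueous acid.

Step 5
Reactants: 7 2,4-bis(triisopropylsilyloxy)phenylacetic acid; 8 (R)-4-benzyloxazolidin-2-one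
Product: 10 (R)-4-benzyl-3-{[2,4-bis(triisopropylsilyloxy)phenyl]acetyl}oxazolidin-2-one, via mixed pivalic anhydride 9 (not isolated)
Conditions: t-BuCOCl, Et3N, THF, −20 °C; then 8, LiCl, rt
Reagents that add atoms: none
Why: N-Acylation of the oxazolidinone through the mixed pivalic anhydride with LiCl/Et3N activation, the usual mild way to attach an arylacetic acid to the auxiliary without strong base.

Step 6
Reactants: 10 (R)-4-benzyl-3-{[2,4-bis(triisopropylsilyloxy)phenyl]acetyl}oxazolidin-2-one; 4 1-bromo-5-(bromomethyl)-2,4-bis(methoxymethoxy)benzene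
Product: 11 (R)-4-benzyl-3-{(2R)-3-[5-bromo-2,4-bis(methoxymethoxy)phenyl]-2-[2,4-bis(triisopropylsilyloxy)phenyl]propanoyl}oxazolidin-2-one
Conditions: NaN(SiMe3)2, THF, −78 °C; then 4, −78 to −40 °C
Reagents that add atoms: none
Why: Evans alkylation: the sodium Z-enolate is chelated to the oxazolidinone carbonyl, the benzyl group of the (R)-auxiliary covers one face and the benzylic bromide enters from the other, which sets the future C3 as R; the low temperature guards the acidic arylacetyl centre against epimerisation.

Step 7
Reactants: 11 (R)-4-benzyl-3-{(2R)-3-[5-bromo-2,4-bis(methoxymethoxy)phenyl]-2-[2,4-bis(triisopropylsilyloxy)phenyl]propanoyl}oxazolidin-2-one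
Product: 12 (2R)-3-[5-bromo-2,4-bis(methoxymethoxy)phenyl]-2-[2,4-bis(triisopropylsilyloxy)phenyl]propan-1-ol
Conditions: LiBH4, MeOH (1 equiv), THF, 0 °C
Reagents that add atoms: none
Why: Reductive cleavage of the N-acyl oxazolidinone gives the primary alcohol and returns the auxiliary; from here on no carbonyl is next to the stereocentre.

Step 8
Reactants: 12 (2R)-3-[5-bromo-2,4-bis(methoxymethoxy)phenyl]-2-[2,4-bis(triisopropylsilyloxy)phenyl]propan-1-ol
Product: 13 4-bromo-6-{(2R)-2-[2,4-bis(triisopropylsilyloxy)phenyl]-3-hydroxypropyl}benzene-1,3-diol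
Conditions: HCl, MeOH, 40 °C
Reagents that add atoms: none
Why: Acid-catalysed acetal exchange with the solvent removes both MOM groups as dimethoxymethane; aryl triisopropylsilyl ethers withstand dilute methanolic HCl, and no alkene is present yet.

Step 9
Reactants: 13 4-bromo-6-{(2R)-2-[2,4-bis(triisopropylsilyloxy)phenyl]-3-hydroxypropyl}benzene-1,3-diol
Product: 14 (3R)-6-bromo-3-[2,4-bis(triisopropylsilyloxy)phenyl]chroman-7-ol
Conditions: PPh3, DIAD, THF (high dilution), 0 °C to rt
Reagents that add atoms: none
Why: Intramolecular Mitsunobu etherification closes ring C by 6-exo-tet displacement at the primary carbon, so C3 is untouched; the silylated 2'-oxygen cannot compete, and dilution disfavours intermolecular alkylation of the free 7-OH.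

Step 10
Reactants: 15 2-methylbut-3-en-2-ol
Product: 16 tert-butyl 2-methylbut-3-en-2-yl carbonate
Conditions: n-BuLi, THF, −78 to 0 °C; then Boc2O
Reagents that add atoms: di-tert-butyl dicarbonate CC(C)(C)OC(=O)OC(=O)OC(C)(C)C
Why: Acylation of the lithium alkoxide of the tertiary allylic alcohol gives the mixed carbonate, the standard ionisable partner for palladium-catalysed allylation.

Step 11
Reactants: 14 (3R)-6-bromo-3-[2,4-bis(triisopropylsilyloxy)phenyl]chroman-7-ol; 16 tert-butyl 2-methylbut-3-en-2-yl carbonate
Product: 17 (3R)-6-bromo-7-(2-methylbut-3-en-2-yloxy)-3-[2,4-bis(triisopropylsilyloxy)phenyl]chroman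
Conditions: Pd(PPh3)4 (cat.), THF, 0 °C
Reagents that add atoms: none
Why: Decarboxylative Tsuji–Trost O-allylation: zerovalent palladium ionises the carbonate, the released tert-butoxide deprotonates the phenol, and the phenoxide attacks the more substituted allyl terminus under kinetic control at low temperature to give the tertiary ether; an electron-rich aryl bromide is not expected to add oxidatively at 0 °C.

Step 12
Reactants: 17 (3R)-6-bromo-7-(2-methylbut-3-en-2-yloxy)-3-[2,4-bis(triisopropylsilyloxy)phenyl]chroman
Product: 18 4-[(3R)-6-bromo-7-(2-methylbut-3-en-2-yloxy)chroman-3-yl]benzene-1,3-diol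
Conditions: Bu4NF, THF, 0 °C
Reagents that add atoms: none
Why: Fluoride cleaves both aryl silyl ethers; the tertiary allyl ether, the aryl bromide and the ring ether are inert to it.

Step 13
Reactants: 18 4-[(3R)-6-bromo-7-(2-methylbut-3-en-2-yloxy)chroman-3-yl]benzene-1,3-diol; 19 prenyl bromide (1-bromo-3-methylbut-2-ene)
Product: 20 2-[(3R)-6-bromo-7-(2-methylbut-3-en-2-yloxy)chroman-3-yl]-5-(3-methylbut-2-enyloxy)phenol
Conditions: K2CO3, acetone, rt (19: 1 equiv)
Reagents that add atoms: none
Why: Williamson etherification with one equivalent of halide; the 4'-phenoxide is unhindered whereas the 2'-oxygen lies beside the branched C3 substituent, so alkylation should occur mainly at O4' (site selectivity from sterics and stoichiometry).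

Step 14
Reactants: 20 2-[(3R)-6-bromo-7-(2-methylbut-3-en-2-yloxy)chroman-3-yl]-5-(3-methylbut-2-enyloxy)phenol
Product: 21 (3R)-6-bromo-7-(2-methylbut-3-en-2-yloxy)-3-[4-(3-methylbut-2-enyloxy)-2-(triisopropylsilyloxy)phenyl]chroman
Conditions: TIPSCl, imidazole, DMAP (cat.), DMF, 40 °C
Reagents that add atoms: triisopropylsilyl chloride CC(C)[Si](Cl)(C(C)C)C(C)C
Why: Silylation of the remaining hindered phenol under mild non-acidic conditions that leave both allyl ethers alone; the bulky silyl group is placed to shield C3' in the next step.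

Step 15
Reactants: 21 (3R)-6-bromo-7-(2-methylbut-3-en-2-yloxy)-3-[4-(3-methylbut-2-enyloxy)-2-(triisopropylsilyloxy)phenyl]chroman
Product: 23 (3R)-6-bromo-3-[4-hydroxy-5-(2-methylbut-3-en-2-yl)-2-(triisopropylsilyloxy)phenyl]-8-(3-methylbut-2-enyl)chroman-7-ol, via mono-rearranged 8-prenyl phenol 22 (not isolated)
Conditions: PhNEt2 (degassed), 130 °C, then 190 °C, sealed tube
Reagents that add atoms: none
Why: Two aromatic Claisen rearrangements run one after the other in one flask, each through a chair-like six-membered transition state that transposes the allyl unit. The tertiary ether on O7 reacts first at the lower temperature and, because C6 carries bromine, can deliver its CH2 terminus only to C8, giving after enolisation the 8-prenyl phenol 22; at the higher temperature the primary prenyl ether on O4' delivers its disubstituted terminus to C5', which forms the aryl–quaternary carbon bond intramolecularly and gives 23. The closest known reactions are the thermal ortho-Claisen rearrangements of aryl prenyl ethers to ortho-(1,1-dimethylallyl)phenols and of aryl 1,1-dimethylallyl ethers to ortho-prenylphenols in N,N-dialkylanilines; only their combination in one molecule is new. No ring is closed and no stereocentre is formed, and C3, with no acidifying neighbour, is not at risk. The selectivity needed is ortho regiochemistry twice: on ring A it is enforced by the bromine at C6, on ring B by the triisopropylsilyloxy group beside C3' together with the usual preference of a meta donor for the remote ortho carbon. The para carbons C4a and C1' are substituted, so the dienones can only enolise and no Cope shift follows. The basic solvent suppresses acid-catalysed ionisation of the tertiary ether and cyclisation of the new ortho-allyl phenols.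

Step 16
Reactants: 23 (3R)-6-bromo-3-[4-hydroxy-5-(2-methylbut-3-en-2-yl)-2-(triisopropylsilyloxy)phenyl]-8-(3-methylbut-2-enyl)chroman-7-ol
Product: 24 (3R)-3-[4-hydroxy-5-(2-methylbut-3-en-2-yl)-2-(triisopropylsilyloxy)phenyl]-8-(3-methylbut-2-enyl)chroman-7-ol
Conditions: Bu3SnH, AIBN (cat.), toluene, 90 °C
Reagents that add atoms: none
Why: Radical-chain hydrodebromination removes the blocking bromine; aryl bromides are reduced much faster than unactivated alkenes are hydrostannylated, and the C6 aryl radical has no alkene within reach for cyclisation.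

Step 17
Reactants: 24 (3R)-3-[4-hydroxy-5-(2-methylbut-3-en-2-yl)-2-(triisopropylsilyloxy)phenyl]-8-(3-methylbut-2-enyl)chroman-7-ol
Product: 25 (3R)-7-(tert-butyldimethylsilyloxy)-3-[4-(tert-butyldimethylsilyloxy)-5-(2-methylbut-3-en-2-yl)-2-(triisopropylsilyloxy)phenyl]-8-(3-methylbut-2-enyl)chroman
Conditions: TBSOTf, 2,6-lutidine, CH2Cl2, −78 to 0 °C
Reagents that add atoms: tert-butyldimethylsilyl trifluoromethanesulfonate CC(C)(C)[Si](C)(C)OS(=O)(=O)C(F)(F)F
Why: Silyl triflate with a hindered base silylates both phenols, including the 4'-OH beside the quaternary carbon, so that no phenol can attack the epoxide made in step 18.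

Step 18
Reactants: 25 (3R)-7-(tert-butyldimethylsilyloxy)-3-[4-(tert-butyldimethylsilyloxy)-5-(2-methylbut-3-en-2-yl)-2-(triisopropylsilyloxy)phenyl]-8-(3-methylbut-2-enyl)chroman
Product: 26 (3R)-7-(tert-butyldimethylsilyloxy)-3-[4-(tert-butyldimethylsilyloxy)-5-(2-methylbut-3-en-2-yl)-2-(triisopropylsilyloxy)phenyl]-8-[(3,3-dimethyloxiran-2-yl)methyl]chroman (both epimers at the oxirane carbon)
Conditions: mCPBA, NaHCO3, CH2Cl2, 0 °C
Reagents that add atoms: 3-chloroperoxybenzoic acid OOC(=O)c1cccc(Cl)c1
Why: Prilezhaev epoxidation: the trisubstituted electron-rich alkene reacts far faster with a peracid than the monosubstituted neopentyl-type vinyl group, and the NaHCO3 buffer prevents acid opening; the new oxirane carbon forms as both epimers, which does not matter because it becomes CH2 in step 19.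

Step 19
Reactants: 26 (3R)-7-(tert-butyldimethylsilyloxy)-3-[4-(tert-butyldimethylsilyloxy)-5-(2-methylbut-3-en-2-yl)-2-(triisopropylsilyloxy)phenyl]-8-[(3,3-dimethyloxiran-2-yl)methyl]chroman (both epimers at the oxirane carbon)
Product: 27 4-{(3R)-7-(tert-butyldimethylsilyloxy)-3-[4-(tert-butyldimethylsilyloxy)-5-(2-methylbut-3-en-2-yl)-2-(triisopropylsilyloxy)phenyl]chroman-8-yl}-2-methylbutan-2-ol
Conditions: LiBHEt3, THF, 0 °C
Reagents that add atoms: none
Why: SN2 hydride opening of the trisubstituted epoxide at its less substituted secondary carbon gives the tertiary alcohol without acid; aryl silyl ethers, the terminal alkene and the ring ether are inert to the borohydride.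

Step 20
Reactants: 27 4-{(3R)-7-(tert-butyldimethylsilyloxy)-3-[4-(tert-butyldimethylsilyloxy)-5-(2-methylbut-3-en-2-yl)-2-(triisopropylsilyloxy)phenyl]chroman-8-yl}-2-methylbutan-2-ol
Product: 28 4-[(3R)-7-hydroxy-8-(3-hydroxy-3-methylbutyl)chroman-3-yl]-6-(2-methylbut-3-en-2-yl)benzene-1,3-diol (CNP0420388.1)
Conditions: Bu4NF, AcOH, THF, 0 °C to rt
Reagents that add atoms: none
Why: Fluoride removes the two tert-butyldimethylsilyl groups and the triisopropylsilyl group in one buffered, non-acidic operation, so the tertiary alcohol cannot close onto O7 and the ortho-allyl phenol cannot cyclise.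

## Compound list

1 | 5-bromo-2,4-dihydroxybenzaldehyde | O=Cc1cc(Br)c(O)cc1O | starting material
2 | 5-bromo-2,4-bis(methoxymethoxy)benzaldehyde | O=Cc1cc(Br)c(OCOC)cc1OCOC | intermediate
3 | [5-bromo-2,4-bis(methoxymethoxy)phenyl]methanol | OCc1cc(Br)c(OCOC)cc1OCOC | intermediate
4 | 1-bromo-5-(bromomethyl)-2,4-bis(methoxymethoxy)benzene | BrCc1cc(Br)c(OCOC)cc1OCOC | intermediate
5 | 2,4-dihydroxyphenylacetic acid | OC(=O)Cc1ccc(O)cc1O | starting material
6 | triisopropylsilyl 2,4-bis(triisopropylsilyloxy)phenylacetate | CC(C)[Si](C(C)C)(C(C)C)OC(=O)Cc1ccc(O[Si](C(C)C)(C(C)C)C(C)C)cc1O[Si](C(C)C)(C(C)C)C(C)C | intermediate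
7 | 2,4-bis(triisopropylsilyloxy)phenylacetic acid | OC(=O)Cc1ccc(O[Si](C(C)C)(C(C)C)C(C)C)cc1O[Si](C(C)C)(C(C)C)C(C)C | intermediate
8 | (R)-4-benzyloxazolidin-2-one | O=C1N[C@H](Cc2ccccc2)CO1 | starting material
9 | 2,4-bis(triisopropylsilyloxy)phenylacetic pivalic anhydride | CC(C)(C)C(=O)OC(=O)Cc1ccc(O[Si](C(C)C)(C(C)C)C(C)C)cc1O[Si](C(C)C)(C(C)C)C(C)C | intermediate
10 | (R)-4-benzyl-3-{[2,4-bis(triisopropylsilyloxy)phenyl]acetyl}oxazolidin-2-one | O=C1OC[C@@H](Cc2ccccc2)N1C(=O)Cc1ccc(O[Si](C(C)C)(C(C)C)C(C)C)cc1O[Si](C(C)C)(C(C)C)C(C)C | intermediate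
11 | (R)-4-benzyl-3-{(2R)-3-[5-bromo-2,4-bis(methoxymethoxy)phenyl]-2-[2,4-bis(triisopropylsilyloxy)phenyl]propanoyl}oxazolidin-2-one | O=C1OC[C@@H](Cc2ccccc2)N1C(=O)[C@H](Cc1cc(Br)c(OCOC)cc1OCOC)c1ccc(O[Si](C(C)C)(C(C)C)C(C)C)cc1O[Si](C(C)C)(C(C)C)C(C)C | intermediate
12 | (2R)-3-[5-bromo-2,4-bis(methoxymethoxy)phenyl]-2-[2,4-bis(triisopropylsilyloxy)phenyl]propan-1-ol | OC[C@H](Cc1cc(Br)c(OCOC)cc1OCOC)c1ccc(O[Si](C(C)C)(C(C)C)C(C)C)cc1O[Si](C(C)C)(C(C)C)C(C)C | intermediate
13 | 4-bromo-6-{(2R)-2-[2,4-bis(triisopropylsilyloxy)phenyl]-3-hydroxypropyl}benzene-1,3-diol | OC[C@H](Cc1cc(Br)c(O)cc1O)c1ccc(O[Si](C(C)C)(C(C)C)C(C)C)cc1O[Si](C(C)C)(C(C)C)C(C)C | intermediate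
14 | (3R)-6-bromo-3-[2,4-bis(triisopropylsilyloxy)phenyl]chroman-7-ol | CC(C)[Si](C(C)C)(C(C)C)Oc1ccc([C@@H]2COc3cc(O)c(Br)cc3C2)c(O[Si](C(C)C)(C(C)C)C(C)C)c1 | intermediate
15 | 2-methylbut-3-en-2-ol | C=CC(C)(C)O | starting material
16 | tert-butyl 2-methylbut-3-en-2-yl carbonate | C=CC(C)(C)OC(=O)OC(C)(C)C | intermediate
17 | (3R)-6-bromo-7-(2-methylbut-3-en-2-yloxy)-3-[2,4-bis(triisopropylsilyloxy)phenyl]chroman | CC(C)[Si](C(C)C)(C(C)C)Oc1ccc([C@@H]2COc3cc(OC(C)(C)C=C)c(Br)cc3C2)c(O[Si](C(C)C)(C(C)C)C(C)C)c1 | intermediate
18 | 4-[(3R)-6-bromo-7-(2-methylbut-3-en-2-yloxy)chroman-3-yl]benzene-1,3-diol | Oc1ccc([C@@H]2COc3cc(OC(C)(C)C=C)c(Br)cc3C2)c(O)c1 | intermediate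
19 | prenyl bromide (1-bromo-3-methylbut-2-ene) | CC(C)=CCBr | starting material
20 | 2-[(3R)-6-bromo-7-(2-methylbut-3-en-2-yloxy)chroman-3-yl]-5-(3-methylbut-2-enyloxy)phenol | CC(C)=CCOc1ccc([C@@H]2COc3cc(OC(C)(C)C=C)c(Br)cc3C2)c(O)c1 | intermediate
21 | (3R)-6-bromo-7-(2-methylbut-3-en-2-yloxy)-3-[4-(3-methylbut-2-enyloxy)-2-(triisopropylsilyloxy)phenyl]chroman | CC(C)=CCOc1ccc([C@@H]2COc3cc(OC(C)(C)C=C)c(Br)cc3C2)c(O[Si](C(C)C)(C(C)C)C(C)C)c1 | intermediate
22 | (3R)-6-bromo-8-(3-methylbut-2-enyl)-3-[4-(3-methylbut-2-enyloxy)-2-(triisopropylsilyloxy)phenyl]chroman-7-ol | CC(C)=CCOc1ccc([C@@H]2COc3c(CC=C(C)C)c(O)c(Br)cc3C2)c(O[Si](C(C)C)(C(C)C)C(C)C)c1 | intermediate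
23 | (3R)-6-bromo-3-[4-hydroxy-5-(2-methylbut-3-en-2-yl)-2-(triisopropylsilyloxy)phenyl]-8-(3-methylbut-2-enyl)chroman-7-ol | C=CC(C)(C)c1cc([C@@H]2COc3c(CC=C(C)C)c(O)c(Br)cc3C2)c(O[Si](C(C)C)(C(C)C)C(C)C)cc1O | intermediate
24 | (3R)-3-[4-hydroxy-5-(2-methylbut-3-en-2-yl)-2-(triisopropylsilyloxy)phenyl]-8-(3-methylbut-2-enyl)chroman-7-ol | C=CC(C)(C)c1cc([C@@H]2COc3c(CC=C(C)C)c(O)ccc3C2)c(O[Si](C(C)C)(C(C)C)C(C)C)cc1O | intermediate
25 | (3R)-7-(tert-butyldimethylsilyloxy)-3-[4-(tert-butyldimethylsilyloxy)-5-(2-methylbut-3-en-2-yl)-2-(triisopropylsilyloxy)phenyl]-8-(3-methylbut-2-enyl)chroman | C=CC(C)(C)c1cc([C@@H]2COc3c(CC=C(C)C)c(O[Si](C)(C)C(C)(C)C)ccc3C2)c(O[Si](C(C)C)(C(C)C)C(C)C)cc1O[Si](C)(C)C(C)(C)C | intermediate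
26 | (3R)-7-(tert-butyldimethylsilyloxy)-3-[4-(tert-butyldimethylsilyloxy)-5-(2-methylbut-3-en-2-yl)-2-(triisopropylsilyloxy)phenyl]-8-[(3,3-dimethyloxiran-2-yl)methyl]chroman (both epimers at the oxirane carbon) | C=CC(C)(C)c1cc([C@@H]2COc3c(CC4OC4(C)C)c(O[Si](C)(C)C(C)(C)C)ccc3C2)c(O[Si](C(C)C)(C(C)C)C(C)C)cc1O[Si](C)(C)C(C)(C)C | intermediate
27 | 4-{(3R)-7-(tert-butyldimethylsilyloxy)-3-[4-(tert-butyldimethylsilyloxy)-5-(2-methylbut-3-en-2-yl)-2-(triisopropylsilyloxy)phenyl]chroman-8-yl}-2-methylbutan-2-ol | C=CC(C)(C)c1cc([C@@H]2COc3c(CCC(C)(C)O)c(O[Si](C)(C)C(C)(C)C)ccc3C2)c(O[Si](C(C)C)(C(C)C)C(C)C)cc1O[Si](C)(C)C(C)(C)C | intermediate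
28 | 4-[(3R)-7-hydroxy-8-(3-hydroxy-3-methylbutyl)chroman-3-yl]-6-(2-methylbut-3-en-2-yl)benzene-1,3-diol (CNP0420388.1) | C=CC(C)(C)c1cc([C@@H]2COc3c(ccc(O)c3CCC(C)(C)O)C2)c(O)cc1O | target

## Step count and risks

Total: 20 steps. Longest linear sequence: 17 steps (steps 1–3, 6–9 and 11–20, from aldehyde 1).

**Step 15 (key step).** The ring-B ether needs a much higher temperature than the ring-A ether, so the first-formed phenols sit in the hot solution for a long time. The likely failures are thermal loss of the tertiary allyl group from O7 as isoprene before it shifts, and ene-type (abnormal Claisen) isomerisation or ring closure of the 4'-hydroxy-5'-(1,1-dimethylallyl) unit to a coumaran. A catalyst such as Eu(fod)3 might lower the temperature, but the fallback changes the step itself. From 21, the rearrangement is run in N,N-diethylaniline containing acetic anhydride and NaOAc, so that each phenol is acetylated as it forms and the O–H that the side reactions need is removed. This gives (3R)-7-acetoxy-3-[4-acetoxy-5-(2-methylbut-3-en-2-yl)-2-(triisopropylsilyloxy)phenyl]-6-bromo-8-(3-methylbut-2-enyl)chroman F1. Brief methanolysis (K2CO3, MeOH, 0 °C) cleaves both aryl acetates but not the hindered aryl silyl ether, and the route is rejoined at 23.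

**Step 11.** Zerovalent palladium may insert into the C6–Br bond, or the kinetically formed tertiary ether may re-ionise and isomerise to the linear prenyl ether, because the ortho-bromophenoxide is a good leaving group. Fallback from 14: copper-catalysed propargylation with 3-chloro-3-methylbut-1-yne (CuCl2 cat., DBU, MeCN, 0 °C) gives (3R)-6-bromo-7-(2-methylbut-3-yn-2-yloxy)-3-[2,4-bis(triisopropylsilyloxy)phenyl]chroman F2, which cannot isomerise. Semi-hydrogenation (H2, Pd/CaCO3 poisoned with Pb(OAc)2, quinoline) then returns to the route at 17.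

**Step 13.** Alkylation may be poorly site-selective, giving the 2'-ether or the bis-ether, because the two phenols differ only in steric access. Fallback from 17: the less hindered 4'-O-silyl ether alone is cleaved with one equivalent of Bu4NF at −78 °C, giving 4-[(3R)-6-bromo-7-(2-methylbut-3-en-2-yloxy)chroman-3-yl]-3-(triisopropylsilyloxy)phenol F3; material cleaved at the wrong site or twice can be re-silylated to 17. Alkylation of F3 with 19 and K2CO3 is then unambiguous and rejoins the route at 21, bypassing 18 and 20.

**Step 9.** The more acidic 7-OH (ortho to bromine) may be alkylated intermolecularly, or the activated alcohol may be captured by the hydrazide, leading to oligomers instead of ring closure. Fallback from 12, with the phenols still protected: mesylation (MsCl, Et3N) gives (2R)-3-[5-bromo-2,4-bis(methoxymethoxy)phenyl]-2-[2,4-bis(triisopropylsilyloxy)phenyl]propyl methanesulfonate F4. Methanolic HCl then gives (2R)-3-(5-bromo-2,4-dihydroxyphenyl)-2-[2,4-bis(triisopropylsilyloxy)phenyl]propyl methanesulfonate F5. K2CO3 in MeCN at high dilution closes ring C by phenoxide displacement and rejoins the route at 14.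

**Step 16.** Stannyl radicals may add to the terminal alkene, or the chain may be slowed by the hindered phenols, so debromination could be incomplete. Fallback from 23, by a polar instead of a radical mechanism: palladium-catalysed transfer hydrogenolysis (Pd(OAc)2, PPh3, HCO2H, Et3N, DMF, 80 °C). Zerovalent palladium inserts into C6–Br, formate supplies hydride and reductive elimination gives 24 directly; no new compound is involved.

## Further compounds

F1 | step 15 | (3R)-7-acetoxy-3-[4-acetoxy-5-(2-methylbut-3-en-2-yl)-2-(triisopropylsilyloxy)phenyl]-6-bromo-8-(3-methylbut-2-enyl)chroman | C=CC(C)(C)c1cc([C@@H]2COc3c(CC=C(C)C)c(OC(C)=O)c(Br)cc3C2)c(O[Si](C(C)C)(C(C)C)C(C)C)cc1OC(C)=O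
F2 | step 11 | (3R)-6-bromo-7-(2-methylbut-3-yn-2-yloxy)-3-[2,4-bis(triisopropylsilyloxy)phenyl]chroman | CC(C)[Si](C(C)C)(C(C)C)Oc1ccc([C@@H]2COc3cc(OC(C)(C)C#C)c(Br)cc3C2)c(O[Si](C(C)C)(C(C)C)C(C)C)c1
F3 | step 13 | 4-[(3R)-6-bromo-7-(2-methylbut-3-en-2-yloxy)chroman-3-yl]-3-(triisopropylsilyloxy)phenol | Oc1ccc([C@@H]2COc3cc(OC(C)(C)C=C)c(Br)cc3C2)c(O[Si](C(C)C)(C(C)C)C(C)C)c1
F4 | step 9 | (2R)-3-[5-bromo-2,4-bis(methoxymethoxy)phenyl]-2-[2,4-bis(triisopropylsilyloxy)phenyl]propyl methanesulfonate | CS(=O)(=O)OC[C@H](Cc1cc(Br)c(OCOC)cc1OCOC)c1ccc(O[Si](C(C)C)(C(C)C)C(C)C)cc1O[Si](C(C)C)(C(C)C)C(C)C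
F5 | step 9 | (2R)-3-(5-bromo-2,4-dihydroxyphenyl)-2-[2,4-bis(triisopropylsilyloxy)phenyl]propyl methanesulfonate | CS(=O)(=O)OC[C@H](Cc1cc(Br)c(O)cc1O)c1ccc(O[Si](C(C)C)(C(C)C)C(C)C)cc1O[Si](C(C)C)(C(C)C)C(C)C
F0 | step 16 | none | none
A1 | alternative 1 | (3R)-3-[2,4-bis(tert-butyldimethylsilyloxy)-5-(2-methylbut-3-en-2-yl)phenyl]-8-[3-methyl-3-(triethylsilyloxy)butyl]chroman-7-ol | C=CC(C)(C)c1cc([C@@H]2COc3c(ccc(O)c3CCC(C)(C)O[Si](CC)(CC)CC)C2)c(O[Si](C)(C)C(C)(C)C)cc1O[Si](C)(C)C(C)(C)C
A2 | alternative 1 | 2-{(2R)-2-[2,4-bis(tert-butyldimethylsilyloxy)-5-(2-methylbut-3-en-2-yl)phenyl]-3-[5-methyl-5-(triethylsilyloxy)hex-1-ynyloxy]propyl}cyclobut-2-en-1-one | C=CC(C)(C)c1cc([C@@H](CC2=CCC2=O)COC#CCCC(C)(C)O[Si](CC)(CC)CC)c(O[Si](C)(C)C(C)(C)C)cc1O[Si](C)(C)C(C)(C)C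
A3 | alternative 2 | pinacol boronate of the 1-(ring B)-2-(ring A)ethyl unit: 2-{1-[2,4-bis(tert-butyldimethylsilyloxy)-5-(2-methylbut-3-en-2-yl)phenyl]-2-[4-(tert-butyldimethylsilyloxy)-2-(methoxymethoxy)-3-(3-methyl-3-triethylsilyloxybutyl)phenyl]ethyl}-4,4,5,5-tetramethyl-1,3,2-dioxaborolane, configuration as drawn | C=CC(C)(C)c1cc([C@@H](Cc2ccc(O[Si](C)(C)C(C)(C)C)c(CCC(C)(C)O[Si](CC)(CC)CC)c2OCOC)B2OC(C)(C)C(C)(C)O2)c(O[Si](C)(C)C(C)(C)C)cc1O[Si](C)(C)C(C)(C)C
A4 | alternative 2 | 2-[2,4-bis(tert-butyldimethylsilyloxy)-5-(2-methylbut-3-en-2-yl)phenyl]-4,4,5,5-tetramethyl-1,3,2-dioxaborolane | C=CC(C)(C)c1cc(B2OC(C)(C)C(C)(C)O2)c(O[Si](C)(C)C(C)(C)C)cc1O[Si](C)(C)C(C)(C)C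
A5 | alternative 2 | vinyllithium | [Li]C=C
A6 | alternative 2 | 4-(tert-butyldimethylsilyloxy)-2-(methoxymethoxy)-3-[3-methyl-3-(triethylsilyloxy)butyl]phenyl trifluoromethanesulfonate | O=S(=O)(Oc1ccc(O[Si](C)(C)C(C)(C)C)c(CCC(C)(C)O[Si](CC)(CC)CC)c1OCOC)C(F)(F)F
A7 | alternative 3 | (3R)-3-[2,4-bis(tert-butyldimethylsilyloxy)-5-(2-methylbut-3-en-2-yl)phenyl]-7-(tert-butyldimethylsilyloxy)-8-[3-methyl-3-(triethylsilyloxy)butyl]chroman-2-one | C=CC(C)(C)c1cc([C@@H]2C(=O)Oc3c(ccc(O[Si](C)(C)C(C)(C)C)c3CCC(C)(C)O[Si](CC)(CC)CC)C2)c(O[Si](C)(C)C(C)(C)C)cc1O[Si](C)(C)C(C)(C)C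
A8 | alternative 3 | 3-(tert-butyldimethylsilyloxy)-2-[3-methyl-3-(triethylsilyloxy)butyl]-6-(tosylmethyl)phenol | Cc1ccc(cc1)S(=O)(=O)Cc1ccc(O[Si](C)(C)C(C)(C)C)c(CCC(C)(C)O[Si](CC)(CC)CC)c1O
A9 | alternative 3 | 3-(tert-butyldimethylsilyloxy)-6-methylidene-2-[3-methyl-3-(triethylsilyloxy)butyl]cyclohexa-2,4-dien-1-one | C=C1C=CC(O[Si](C)(C)C(C)(C)C)=C(CCC(C)(C)O[Si](CC)(CC)CC)C1=O
A10 | alternative 3 | 2-[2,4-bis(tert-butyldimethylsilyloxy)-5-(2-methylbut-3-en-2-yl)phenyl]acetic acid | C=CC(C)(C)c1cc(CC(=O)O)c(O[Si](C)(C)C(C)(C)C)cc1O[Si](C)(C)C(C)(C)C
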